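At early times a mole of starting material, the limiting reagent, leaves mainly by two routes, a first-order one into the ring and a second-order one into the open dimer, and this ledger follows it down each.

    starting material → ring (k1 = 1.7 /min)
    2 starting material → open dimer (k2 = 1.2 /M/min)
    ring → over-reaction product (k3 = 0.062 /min)
    starting material ⇌ dormant form (K4 = 1.8, k4 = 0.18 /min)
    starting material + open dimer → open trimer (k5 = 3.3 /M/min)

the same everywhere: starting material 1.0 M

| charge | time |
|---|---|
| Saturday's | 60 min |
| Sunday's | 30 min |
| Tuesday's | 120 min |

- which of these there is most of at the end, counted by the starting material in it, Saturday's (open dimer / open trimer / ring / over-reaction product)
- which of these there is most of at the end, counted by the starting material in it, Sunday's (open dimer / open trimer / ring / over-reaction product)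
- which of these there is most of at the end, counted by the starting material in it, Tuesday's (open dimer / open trimer / ring / over-reaction product)
- how much there is at the end of the one of these that leads, in percent of the starting material charged: Saturday's
- how much there is at the end of the one of these that leads, in percent of the starting material charged: Sunday's
- how much there is at the end of the one of these that leads, in percent of the starting material charged: Tuesday's

- a species is counted by the starting material in it: one open dimer counts as two
- a species is counted by the starting material in it: one open trimer counts as three
- for a step with 2 of a species take k times the square, and two of it per event
- run time (Saturday's): 60 min

First entry. The crossover concentration c× is the level of starting material at which ring and open dimer draw on it equally, the ring constant over twice the dimer constant: 0.708 M. At level S the ring takes the share c×/(c×+S), so as S falls from the charge c to nothing, the ring side collects c× ln(1+c/c×), which is 0.624 M. The rest leaves 0.188 M of open dimer.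

Second round. That dimer also eats starting material on its way to the open trimer. It rises from nothing, so its mean is taken as half of that amount, which adds 0.311 /min to the first-order loss and raises the crossover in the denominator to c′ = 0.838 M. The ring side becomes c× ln(1+c/c′), or 0.556 M, and the open side holds the remaining 0.444 M.

The dormant form gets no line of its own in this reckoning, because it is fed at 0.18 /min, far slower than the ring's 1.7 /min, and its way back alone has a half-life of 6.93 min, shorter than Sunday's 30 min.

Last entry. The ring side passes into over-reaction product at 0.062 /min, which books 54.3% on Saturday's, 47.0% on Sunday's and 55.6% on Tuesday's. This reckoning leaves 8.66% in Sunday's ring. The open side together, 44.4%, stands below Sunday's product, so this reckoning puts over-reaction product first on each day.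

The forecast, treating the run as “a fast burst followed by a slow tail”, also names over-reaction product on Saturday's, Sunday's and Tuesday's, at 57%, 48.4% and 58.5%, each higher than this reckoning.

The simulation puts over-reaction product ahead at 56.1%, 47.6% and 57.7%, with open trimer behind it on each day. Tuesday's open side stands at 42.2% against the booked 44.4%, and waiting longer changes Tuesday's product by little: 57.8% after 1200 min. For a neighbour of Tuesday's charged with 2.5 M, the same reckoning gives c′ = 1.20 M and a ring side of 31.9% of its charge. That neighbour flask ends with over-reaction product at 35.5%, less than the 49.7% in open trimer.

(The constants are those of an exercise; the run is a simulation.)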